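The ratio of the two capture rates, target over other capture product, is what we follow in this flask, from the steps and charges below.

solid substrate 2.5 M; second nucleophile 2.00 M; capture agent 0.0500 M; gas 200 mM (held); time 12 d

    starting material → open intermediate (k1 = 3.7 × 10⁻⁵ s⁻¹)
    first nucleophile + open intermediate → target (k2 = 0.025 M⁻¹ s⁻¹)
    second nucleophile + open intermediate → other capture product (k3 = 0.0071 M⁻¹ s⁻¹)
    solid substrate ⇌ starting material, rate k4*(cs4 - [starting material]) while solid is left; crystals form when [starting material] > cs4 (cs4 = 1.2 M, k4 = 1.8 × 10⁻⁵ s⁻¹)
    open intermediate + capture agent → trapped intermediate (k5 = 3.4 × 10⁻⁶ M⁻¹ s⁻¹)
    gas ⇌ first nucleophile, rate k6*(csat - [first nucleophile]) (k6 = 1.1 × 10⁻⁴ s⁻¹, csat = 200 mM)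

- the state of affairs at 12 d: stopped, and by what, or still going (for what has run out or reacted, a solid counts together with what of it has only dissolved) (it is still moving / the second nucleophile has run out first / all of the solid substrate has reacted)
- part of the solid substrate that has turned into other species by 12 d (what has only dissolved does not count)
- the target standing at 12 d, as a percentage of the solid substrate charged
- the other capture product standing at 12 d, as a percentage of the solid substrate charged

- solid, in amounts per volume of the solution: solid substrate
- at the start none of first nucleophile is dissolved
- at the start none of the solid substrate is in solution
- what has only dissolved of solid substrate counts as not reacted
- the reaction counts as stopped when no species that holds the solid substrate changes by six tenths of a point or more over the second half of the time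
- run time (flask): 12 d

We climb from the fastest clock to the slowest. An open intermediate lasts about 52.1 s, much shorter than the 2.53 h in which the gas refills the first nucleophile, so we treat it as a steady-state species. Its half-life against the capture agent is 47 d, far longer than its lifetime, so we drop that path.

Next, the starting material levels off near 0.393 M, where dissolving equals opening, and while solid remains it feeds the captures at 0.0523 M h⁻¹. The charge therefore lasts about 47.8 h, shorter than the run.

The gas refills in 2.53 h, shorter than the charge lasts, so we let [first nucleophile] follow the feed. If about a third of the feed becomes target, the gas must replace that much, which holds [first nucleophile] near 0.156 M. We call the rate constant of the target step times this [first nucleophile], divided by the rate constant of the other capture step, the even point, the [second nucleophile] at which both captures run equally fast: 0.549 M. The selectivity factor is then the even point over [second nucleophile], so with [first nucleophile] held at that value, target formed equals the even point times ln(charged over remaining [second nucleophile]).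

Trying 0.400 M of second nucleophile left gives 0.884 M of target and 1.60 M of other capture product, together 2.48 M against the 2.5 M charged. We commit to 35.4% target and 64.6% other capture product, with the solid substrate used up after about 47.8 h.

The forecast says all of the solid substrate has reacted, conversion 100%, target 36% and other capture product 64%, its ground being “the gas-fed first nucleophile, held somewhat below saturation, competing against the second nucleophile”.

The simulation gives: all of the solid substrate has reacted, with conversion 100%, target 35.8% and other capture product 64.2%. In this flask 20% of the charged second nucleophile stands at 12.0 d. The neighbour flask with 1.5 M of solid substrate keeps the same charge of second nucleophile and ends with 47% of it left. The even point of 0.549 M turns that remainder into 0.414 M of target, which is 27.6% of that flask's solid substrate, and the simulation of that flask gives 29.4%.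

(The constants are made up; no experiment stands behind them.)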